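**Strategy.** Cutting the C7–C6a bond of the indane ring (a Friedel–Crafts closure in the forward sense) leaves the cyclobutane C1–C2–C2a–C7a carrying C7 as a carboxyl carbon on C7a and a symmetric 3,5-dimethoxyphenyl group on C2a whose two ortho carbons are equivalent. That cyclobutane is made in one operation by photochemical Wolff ring contraction of a trans-3,4-diaryl-2-diazo-5,5-dimethylcyclopentanone: C1 shifts from C7 to C7a, forming the C7a–C1 bond, and methanol captures the ketene. The step exploits the quaternary C1 beside C7: only C7a can take the diazo group and only C1 can migrate. The precursor comes from 2,2-dimethylcyclopentane-1,3-dione by arylation, asymmetric hydrogenation, dehydrogenation and trans-selective conjugate arylation.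

Key step: step 9

**Remarks.**
- Atom numbers are those of the cyclobuta[a]indene core of the target: C1 = CMe2, C2 = CH bearing the catechol ring, C2a, C2b, C3–C6 (aromatic), C6a, C7 = CH2, C7a.
- Tosyloxy = 4-methylbenzenesulfonyloxy. The catechol is carried as its bis-tosylate because the ring closure (step 11) and the ether cleavage (step 12) use Lewis acids that acetal-type phenol ethers would not survive. The sulfonates also switch this ring off towards electrophiles.
- Assumption: the (S)-configured P,N ligand in step 5 is taken to give the (R)-ketone; if the sense of induction is the opposite, the enantiomeric ligand is used.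
- C7a, created in step 9, is an epimerisable centre next to the carboxyl group. Compounds 16, 17 and 18 are drawn and named with the carboxyl group cis to the dimethoxyphenyl ring, the arrangement that closes in step 11. A uniform configuration at C7a is not required before that step, and no separation at this centre is planned.

**Step 1**
Reactants: 1 4-bromocatechol
Product: 2 4-bromo-1,2-phenylene bis(4-methylbenzenesulfonate)
Conditions: TsCl, Et3N, DMAP (cat.), CH2Cl2, 0 → 25 °C
Reagents that add atoms: 4-methylbenzenesulfonyl chloride, Cc1ccc(cc1)S(Cl)(=O)=O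
Why: Sulfonylation of both phenols gives aryl sulfonates that withstand the acid, Lewis acid, mild base and palladium steps that follow and that deactivate the catechol ring.

**Step 2**
Reactants: 2 4-bromo-1,2-phenylene bis(4-methylbenzenesulfonate)
Product: 3 4-(4,4,5,5-tetramethyl-1,3,2-dioxaborolan-2-yl)-1,2-phenylene bis(4-methylbenzenesulfonate)
Conditions: bis(pinacolato)diboron, Pd(dppf)Cl2 (3 mol%), KOAc, 1,4-dioxane, 85 °C
Reagents that add atoms: bis(pinacolato)diboron, CC1(C)OB(OC1(C)C)B1OC(C)(C)C(C)(C)O1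
Why: Miyaura borylation takes place at the C–Br bond only, because aryl tosylates do not undergo oxidative addition with this catalyst.

**Step 3**
Reactants: 4 2,2-dimethylcyclopentane-1,3-dione
Product: 5 5,5-dimethyl-4-oxocyclopent-1-en-1-yl trifluoromethanesulfonate
Conditions: Tf2O (1.0 equiv), 2,6-di-tert-butyl-4-methylpyridine, CH2Cl2, 0 → 25 °C
Reagents that add atoms: trifluoromethanesulfonic anhydride, O=S(=O)(OS(=O)(=O)C(F)(F)F)C(F)(F)F
Why: Enol triflate formation on one of two equivalent carbonyl groups; C2 is quaternary, so only one constitution can form, and one equivalent of anhydride limits double triflation.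

**Step 4**
Reactants: 5 5,5-dimethyl-4-oxocyclopent-1-en-1-yl trifluoromethanesulfonate; 3 4-(4,4,5,5-tetramethyl-1,3,2-dioxaborolan-2-yl)-1,2-phenylene bis(4-methylbenzenesulfonate)
Product: 6 2,2-dimethyl-3-[3,4-bis(tosyloxy)phenyl]cyclopent-3-en-1-one
Conditions: Pd(dppf)Cl2 (3 mol%), K3PO4, THF/H2O (5:1), 40 °C
Reagents that add atoms: none
Why: Suzuki–Miyaura coupling of an enol triflate with an arylboronate; the mild phosphate base at 40 °C should keep the β,γ-unsaturated ketone from isomerising into conjugation and leaves the sulfonates alone.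

**Step 5**
Reactants: 6 2,2-dimethyl-3-[3,4-bis(tosyloxy)phenyl]cyclopent-3-en-1-one
Product: 7 (3R)-2,2-dimethyl-3-[3,4-bis(tosyloxy)phenyl]cyclopentan-1-one
Conditions: [Ir(cod)((S)-tBu-PHOX)][B(3,5-(CF3)2C6H3)4] (2 mol%), H2 (50 bar), CH2Cl2, 25 °C
Reagents that add atoms: none
Why: Iridium P,N-ligand catalysed asymmetric hydrogenation of a trisubstituted aryl alkene; the catalyst distinguishes the alkene faces, which are flanked by a quaternary carbon on one side and a CH2 group on the other, and so sets the future C2 as R.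

**Step 6**
Reactants: 7 (3R)-2,2-dimethyl-3-[3,4-bis(tosyloxy)phenyl]cyclopentan-1-one
Product: 9 (4R)-5,5-dimethyl-4-[3,4-bis(tosyloxy)phenyl]cyclopent-2-en-1-one, via silyl enol ether 8 (not isolated)
Conditions: TMSOTf, Et3N, CH2Cl2, 0 °C; then Pd(OAc)2 (1.05 equiv), MeCN, 25 °C
Reagents that add atoms: none
Why: Saegusa–Ito oxidation; only one α-carbon bears hydrogen, so the silyl enol ether forms regiospecifically, and the non-basic conditions leave the benzylic stereocentre alone.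

**Step 7**
Reactants: 9 (4R)-5,5-dimethyl-4-[3,4-bis(tosyloxy)phenyl]cyclopent-2-en-1-one; 10 3,5-dimethoxyphenylboronic acid
Product: 11 (3R,4R)-4-(3,5-dimethoxyphenyl)-2,2-dimethyl-3-[3,4-bis(tosyloxy)phenyl]cyclopentan-1-one
Conditions: [Rh(cod)OH]2 (2.5 mol%), 1,4-dioxane/H2O (10:1), 30 °C
Reagents that add atoms: none
Why: Rhodium-catalysed 1,4-addition of an arylboronic acid (Hayashi–Miyaura reaction); the aryl group is delivered to the face opposite the neighbouring aryl substituent, which sets the future C2a trans to C2, and the base-free hydroxo complex avoids deprotonation of the acidic γ-benzylic hydrogen of the enone.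

**Step 8**
Reactants: 11 (3R,4R)-4-(3,5-dimethoxyphenyl)-2,2-dimethyl-3-[3,4-bis(tosyloxy)phenyl]cyclopentan-1-one
Product: 14 (3R,4R)-2-diazo-3-(3,5-dimethoxyphenyl)-5,5-dimethyl-4-[3,4-bis(tosyloxy)phenyl]cyclopentan-1-one, via lithium enolate 12 (not isolated), via trifluoroacetyl ketone 13 (not isolated)
Conditions: LiN(SiMe3)2, THF, −78 °C; CF3CO2CH2CF3, −78 °C; then 4-acetamidobenzenesulfonyl azide, Et3N, H2O (1 equiv), MeCN, 25 °C
Reagents that add atoms: 4-acetamidobenzenesulfonyl azide, CC(=O)Nc1ccc(cc1)S(=O)(=O)N=[N+]=[N-]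
Why: Detrifluoroacetylative diazo transfer (a Regitz-type diazo transfer): the only enolisable carbon is acylated, and the activated 1,3-dicarbonyl compound takes N2 from the sulfonyl azide with loss of the trifluoroacetyl group; low-temperature amide base avoids alkoxide attack on the sulfonates.

**Step 9**
Reactants: 14 (3R,4R)-2-diazo-3-(3,5-dimethoxyphenyl)-5,5-dimethyl-4-[3,4-bis(tosyloxy)phenyl]cyclopentan-1-one
Product: 16 methyl (1S,2S,3S)-2-(3,5-dimethoxyphenyl)-4,4-dimethyl-3-[3,4-bis(tosyloxy)phenyl]cyclobutane-1-carboxylate, via ketene 15 (not isolated)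
Conditions: hν (365 nm), MeOH/THF (3:1), 0 °C, degassed
Reagents that add atoms: methanol, CO
Why: Irradiation expels N2 from the diazoketone, which the ring holds s-cis, with concerted 1,2-shift of the quaternary carbon C1 from the carbonyl carbon C7 to C7a; this forms the C7a–C1 bond and the cyclobutylidene ketene 15, to which methanol adds before the enol tautomerises to the ester. The closest known reaction type is the photochemical Wolff ring contraction of 2-diazocyclopentanones, 5,5-dimethyl ones included, to cyclobutanecarboxylic acid derivatives. The four-membered ring is closed by contraction of the five-membered ring (a 1,2-alkyl shift), not by end-to-end cyclisation. The new centre C7a is set when the enol is protonated: the dimethoxyphenyl group on C2a shields its own face, so hydrogen should enter anti to it and place the ester cis to that ring as drawn in 16, and because only this arrangement closes in step 11 while the opposite one feeds it by enolisation, complete selectivity is not required here. The step needs the diazo group at C7a and migration of C1 only, which the substrate secures because C1 is quaternary, and C2 and C2a are not involved, so their trans relationship is kept. Light of 365 nm excites only the diazoketone and leaves the aryl sulfonates untouched.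

**Step 10**
Reactants: 16 methyl (1S,2S,3S)-2-(3,5-dimethoxyphenyl)-4,4-dimethyl-3-[3,4-bis(tosyloxy)phenyl]cyclobutane-1-carboxylate
Product: 17 (1S,2S,3S)-2-(3,5-dimethoxyphenyl)-4,4-dimethyl-3-[3,4-bis(tosyloxy)phenyl]cyclobutane-1-carboxylic acid
Conditions: Me3SnOH (8 equiv), 1,2-dichloroethane, 80 °C; aq. HCl wash
Reagents that add atoms: trimethyltin hydroxide, C[Sn](C)(C)O
Why: Tin hydroxide mediated hydrolysis cleaves the methyl ester under neutral conditions and spares the aryl sulfonates that aqueous hydroxide would attack; the reagent is not expected to disturb C7a, and a change of configuration there would in any case be harmless.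

**Step 11**
Reactants: 17 (1S,2S,3S)-2-(3,5-dimethoxyphenyl)-4,4-dimethyl-3-[3,4-bis(tosyloxy)phenyl]cyclobutane-1-carboxylic acid
Product: 19 (2S,2aS,7aS)-4,6-dimethoxy-1,1-dimethyl-2-[3,4-bis(tosyloxy)phenyl]-1,2,2a,7a-tetrahydro-7H-cyclobuta[a]inden-7-one, via acid chloride 18 (not isolated)
Conditions: (COCl)2, DMF (cat.), CH2Cl2, 0 → 25 °C; then SnCl4 (2 equiv), CH2Cl2, −20 → 0 °C
Reagents that add atoms: none
Why: Intramolecular Friedel–Crafts acylation at either of the two equivalent ortho carbons of the dimethoxyphenyl ring (each ortho and para to a methoxy group) forms the C7–C6a bond; only an acyl group cis to that ring can reach it, and material of the opposite configuration at C7a is drawn in through Lewis-acid-promoted enolisation of the acid chloride (reversible loss of HCl to the ketene), so the ring fusion is necessarily cis.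

**Step 12**
Reactants: 19 (2S,2aS,7aS)-4,6-dimethoxy-1,1-dimethyl-2-[3,4-bis(tosyloxy)phenyl]-1,2,2a,7a-tetrahydro-7H-cyclobuta[a]inden-7-one
Product: 20 (2S,2aS,7aS)-6-hydroxy-4-methoxy-1,1-dimethyl-2-[3,4-bis(tosyloxy)phenyl]-1,2,2a,7a-tetrahydro-7H-cyclobuta[a]inden-7-one
Conditions: BCl3 (1.5 equiv), CH2Cl2, −78 → 0 °C
Reagents that add atoms: none
Why: Chelation-controlled demethylation: boron trichloride bridges the ketone oxygen and the C6 methoxy group and cleaves only that ether, leaving the C4 methoxy group and the sulfonates.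

**Step 13**
Reactants: 20 (2S,2aS,7aS)-6-hydroxy-4-methoxy-1,1-dimethyl-2-[3,4-bis(tosyloxy)phenyl]-1,2,2a,7a-tetrahydro-7H-cyclobuta[a]inden-7-one
Product: 22 (2S,2aR,7aS)-4-methoxy-1,1-dimethyl-2-[3,4-bis(tosyloxy)phenyl]-2,2a,7,7a-tetrahydro-1H-cyclobuta[a]inden-6-ol, via aryl ethyl carbonate 21 (not isolated)
Conditions: ClCO2Et, Et3N, THF, 0 °C; then NaBH4, H2O, 0 → 25 °C
Reagents that add atoms: none
Why: Reductive deoxygenation of an ortho-hydroxyaryl ketone through its aryl carbonate: borohydride reduces the ketone, the alkoxide takes over the carbonate and leaves to give an ortho-quinone methide that is reduced again; the basic medium avoids a free benzylic cation next to the cyclobutane.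

**Step 14**
Reactants: 22 (2S,2aR,7aS)-4-methoxy-1,1-dimethyl-2-[3,4-bis(tosyloxy)phenyl]-2,2a,7,7a-tetrahydro-1H-cyclobuta[a]inden-6-ol
Product: 23 (2S,2aR,7aS)-3-bromo-4-methoxy-1,1-dimethyl-2-[3,4-bis(tosyloxy)phenyl]-2,2a,7,7a-tetrahydro-1H-cyclobuta[a]inden-6-ol
Conditions: NBS (1.0 equiv), MeCN, −20 °C
Reagents that add atoms: N-bromosuccinimide, O=C1CCC(=O)N1Br
Why: Electrophilic bromination of the phenol goes para to the free hydroxyl, at C3 (also ortho to the methoxy group); the other open position, C5, lies between two oxygens and is the less reactive site of this 5-alkylresorcinol pattern, and the sulfonylated ring is deactivated.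

**Step 15**
Reactants: 23 (2S,2aR,7aS)-3-bromo-4-methoxy-1,1-dimethyl-2-[3,4-bis(tosyloxy)phenyl]-2,2a,7,7a-tetrahydro-1H-cyclobuta[a]inden-6-ol
Product: 24 (2S,2aR,7aS)-4-methoxy-1,1-dimethyl-3-(3-methylbut-2-en-1-yl)-2-[3,4-bis(tosyloxy)phenyl]-2,2a,7,7a-tetrahydro-1H-cyclobuta[a]inden-6-ol
Conditions: (3-methylbut-2-en-1-yl)zinc bromide (2.5 equiv; from prenyl bromide, Zn, LiCl, THF), Pd(OAc)2 (3 mol%), CPhos (6 mol%), THF, 25 °C
Reagents that add atoms: 1-bromo-3-methylbut-2-ene, CC(C)=CCBr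
Why: Linear-selective Negishi coupling of an allylic zinc reagent with the aryl bromide gives the unrearranged prenyl group; the phenol only consumes one equivalent of the zinc reagent, and the aryl sulfonates add to palladium far more slowly than the bromide.

**Step 16**
Reactants: 24 (2S,2aR,7aS)-4-methoxy-1,1-dimethyl-3-(3-methylbut-2-en-1-yl)-2-[3,4-bis(tosyloxy)phenyl]-2,2a,7,7a-tetrahydro-1H-cyclobuta[a]inden-6-ol
Product: 25 4-[(2S,2aR,7aS)-6-hydroxy-4-methoxy-1,1-dimethyl-3-(3-methylbut-2-en-1-yl)-2,2a,7,7a-tetrahydro-1H-cyclobuta[a]inden-2-yl]benzene-1,2-diol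
Conditions: KOH (10 equiv), EtOH/H2O (2:1), 80 °C, argon; then aq. HCl
Reagents that add atoms: none
Why: Alkaline hydrolysis of the aryl sulfonates (hydroxide attacks sulfur) frees the catechol without touching the methyl ether, the prenyl group or the cyclobutane; air is excluded to protect the catecholate.

**Compound list**

1 | 4-bromocatechol | Oc1ccc(Br)cc1O | starting material
2 | 4-bromo-1,2-phenylene bis(4-methylbenzenesulfonate) | Brc1ccc(OS(=O)(=O)c2ccc(C)cc2)c(OS(=O)(=O)c2ccc(C)cc2)c1 | intermediate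
3 | 4-(4,4,5,5-tetramethyl-1,3,2-dioxaborolan-2-yl)-1,2-phenylene bis(4-methylbenzenesulfonate) | CC1(C)OB(OC1(C)C)c1ccc(OS(=O)(=O)c2ccc(C)cc2)c(OS(=O)(=O)c2ccc(C)cc2)c1 | intermediate
4 | 2,2-dimethylcyclopentane-1,3-dione | CC1(C)C(=O)CCC1=O | starting material
5 | 5,5-dimethyl-4-oxocyclopent-1-en-1-yl trifluoromethanesulfonate | CC1(C)C(=O)CC=C1OS(=O)(=O)C(F)(F)F | intermediate
6 | 2,2-dimethyl-3-[3,4-bis(tosyloxy)phenyl]cyclopent-3-en-1-one | CC1(C)C(=O)CC=C1c1ccc(OS(=O)(=O)c2ccc(C)cc2)c(OS(=O)(=O)c2ccc(C)cc2)c1 | intermediate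
7 | (3R)-2,2-dimethyl-3-[3,4-bis(tosyloxy)phenyl]cyclopentan-1-one | O=C1CC[C@H](c2ccc(OS(=O)(=O)c3ccc(C)cc3)c(OS(=O)(=O)c3ccc(C)cc3)c2)C1(C)C | intermediate
8 | trimethylsilyl enol ether of 7 (not isolated) | C[Si](C)(C)OC1=CC[C@H](c2ccc(OS(=O)(=O)c3ccc(C)cc3)c(OS(=O)(=O)c3ccc(C)cc3)c2)C1(C)C | intermediate
9 | (4R)-5,5-dimethyl-4-[3,4-bis(tosyloxy)phenyl]cyclopent-2-en-1-one | O=C1C=C[C@H](c2ccc(OS(=O)(=O)c3ccc(C)cc3)c(OS(=O)(=O)c3ccc(C)cc3)c2)C1(C)C | intermediate
10 | 3,5-dimethoxyphenylboronic acid | COc1cc(OC)cc(B(O)O)c1 | starting material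
11 | (3R,4R)-4-(3,5-dimethoxyphenyl)-2,2-dimethyl-3-[3,4-bis(tosyloxy)phenyl]cyclopentan-1-one (aryl groups trans) | O=C1C[C@@H](c2cc(OC)cc(OC)c2)[C@H](c2ccc(OS(=O)(=O)c3ccc(C)cc3)c(OS(=O)(=O)c3ccc(C)cc3)c2)C1(C)C | intermediate
12 | lithium enolate of 11 (not isolated) | [Li+].[O-]C1=C[C@@H](c2cc(OC)cc(OC)c2)[C@H](c2ccc(OS(=O)(=O)c3ccc(C)cc3)c(OS(=O)(=O)c3ccc(C)cc3)c2)C1(C)C | intermediate
13 | 5-(trifluoroacetyl) derivative of 11, aryl centres unchanged (not isolated) | O=C1C(C(=O)C(F)(F)F)[C@@H](c2cc(OC)cc(OC)c2)[C@H](c2ccc(OS(=O)(=O)c3ccc(C)cc3)c(OS(=O)(=O)c3ccc(C)cc3)c2)C1(C)C | intermediate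
14 | (3R,4R)-2-diazo-3-(3,5-dimethoxyphenyl)-5,5-dimethyl-4-[3,4-bis(tosyloxy)phenyl]cyclopentan-1-one | O=C1C(=[N+]=[N-])[C@@H](c2cc(OC)cc(OC)c2)[C@H](c2ccc(OS(=O)(=O)c3ccc(C)cc3)c(OS(=O)(=O)c3ccc(C)cc3)c2)C1(C)C | intermediate
15 | trans-2,3-diaryl-4,4-dimethylcyclobutylidene ketene, aryl centres as in 14 (not isolated) | O=C=C1[C@@H](c2cc(OC)cc(OC)c2)[C@H](c2ccc(OS(=O)(=O)c3ccc(C)cc3)c(OS(=O)(=O)c3ccc(C)cc3)c2)C1(C)C | intermediate
16 | methyl (1S,2S,3S)-2-(3,5-dimethoxyphenyl)-4,4-dimethyl-3-[3,4-bis(tosyloxy)phenyl]cyclobutane-1-carboxylate (ester cis to the dimethoxyphenyl group) | COC(=O)[C@H]1[C@@H](c2cc(OC)cc(OC)c2)[C@H](c2ccc(OS(=O)(=O)c3ccc(C)cc3)c(OS(=O)(=O)c3ccc(C)cc3)c2)C1(C)C | intermediate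
17 | (1S,2S,3S)-2-(3,5-dimethoxyphenyl)-4,4-dimethyl-3-[3,4-bis(tosyloxy)phenyl]cyclobutane-1-carboxylic acid | OC(=O)[C@H]1[C@@H](c2cc(OC)cc(OC)c2)[C@H](c2ccc(OS(=O)(=O)c3ccc(C)cc3)c(OS(=O)(=O)c3ccc(C)cc3)c2)C1(C)C | intermediate
18 | (1S,2S,3S)-2-(3,5-dimethoxyphenyl)-4,4-dimethyl-3-[3,4-bis(tosyloxy)phenyl]cyclobutane-1-carbonyl chloride (not isolated) | ClC(=O)[C@H]1[C@@H](c2cc(OC)cc(OC)c2)[C@H](c2ccc(OS(=O)(=O)c3ccc(C)cc3)c(OS(=O)(=O)c3ccc(C)cc3)c2)C1(C)C | intermediate
19 | (2S,2aS,7aS)-4,6-dimethoxy-1,1-dimethyl-2-[3,4-bis(tosyloxy)phenyl]-1,2,2a,7a-tetrahydro-7H-cyclobuta[a]inden-7-one | COc1cc(OC)c2c(c1)[C@@H]1[C@H](C2=O)C(C)(C)[C@H]1c1ccc(OS(=O)(=O)c2ccc(C)cc2)c(OS(=O)(=O)c2ccc(C)cc2)c1 | intermediate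
20 | (2S,2aS,7aS)-6-hydroxy-4-methoxy-1,1-dimethyl-2-[3,4-bis(tosyloxy)phenyl]-1,2,2a,7a-tetrahydro-7H-cyclobuta[a]inden-7-one | COc1cc(O)c2c(c1)[C@@H]1[C@H](C2=O)C(C)(C)[C@H]1c1ccc(OS(=O)(=O)c2ccc(C)cc2)c(OS(=O)(=O)c2ccc(C)cc2)c1 | intermediate
21 | ethyl carbonate of the C6 phenol of 20 (not isolated) | COc1cc(OC(=O)OCC)c2c(c1)[C@@H]1[C@H](C2=O)C(C)(C)[C@H]1c1ccc(OS(=O)(=O)c2ccc(C)cc2)c(OS(=O)(=O)c2ccc(C)cc2)c1 | intermediate
22 | (2S,2aR,7aS)-4-methoxy-1,1-dimethyl-2-[3,4-bis(tosyloxy)phenyl]-2,2a,7,7a-tetrahydro-1H-cyclobuta[a]inden-6-ol | COc1cc(O)c2c(c1)[C@@H]1[C@H](C2)C(C)(C)[C@H]1c1ccc(OS(=O)(=O)c2ccc(C)cc2)c(OS(=O)(=O)c2ccc(C)cc2)c1 | intermediate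
23 | (2S,2aR,7aS)-3-bromo-4-methoxy-1,1-dimethyl-2-[3,4-bis(tosyloxy)phenyl]-2,2a,7,7a-tetrahydro-1H-cyclobuta[a]inden-6-ol | COc1cc(O)c2c(c1Br)[C@@H]1[C@H](C2)C(C)(C)[C@H]1c1ccc(OS(=O)(=O)c2ccc(C)cc2)c(OS(=O)(=O)c2ccc(C)cc2)c1 | intermediate
24 | (2S,2aR,7aS)-4-methoxy-1,1-dimethyl-3-(3-methylbut-2-en-1-yl)-2-[3,4-bis(tosyloxy)phenyl]-2,2a,7,7a-tetrahydro-1H-cyclobuta[a]inden-6-ol | COc1cc(O)c2c(c1CC=C(C)C)[C@@H]1[C@H](C2)C(C)(C)[C@H]1c1ccc(OS(=O)(=O)c2ccc(C)cc2)c(OS(=O)(=O)c2ccc(C)cc2)c1 | intermediate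
25 | 4-[(2S,2aR,7aS)-6-hydroxy-4-methoxy-1,1-dimethyl-3-(3-methylbut-2-en-1-yl)-2,2a,7,7a-tetrahydro-1H-cyclobuta[a]inden-2-yl]benzene-1,2-diol (CNP0236667.1) | COc1cc(O)c2c(c1CC=C(C)C)[C@@H]1[C@H](C2)C(C)(C)[C@H]1c1ccc(O)c(O)c1 | target

**Step count.** Total: 16 steps. Longest linear sequence: 15 steps (steps 1, 2 and 4–16, from 4-bromocatechol).

**Steps most likely to fail**

Step 9. The contraction to the strained four-membered ring may lose out to a 1,2-hydrogen shift of the carbene (which would give a conjugated enone) or to O–H insertion into methanol. The fallback sets out from ketone 11. Its lithium enolate 12 (LiN(SiMe3)2, THF, −78 °C) is brominated with NBS on the face away from the neighbouring aryl group to (3R,4R,5R)-5-bromo-4-(3,5-dimethoxyphenyl)-2,2-dimethyl-3-[3,4-bis(tosyloxy)phenyl]cyclopentan-1-one F1. NaOMe in MeOH/THF at 0 °C then triggers a semibenzilic (quasi-Favorskii) ring contraction: methoxide adds to C7 and C1 shifts to C7a as bromide leaves. C1 has no hydrogen, so no cyclopropanone pathway competes. Because the shift inverts C7a, the expected product is methyl (1R,2S,3S)-2-(3,5-dimethoxyphenyl)-4,4-dimethyl-3-[3,4-bis(tosyloxy)phenyl]cyclobutane-1-carboxylate F2, with the ester trans to the dimethoxyphenyl group. Me3SnOH as in step 10 gives (1R,2S,3S)-2-(3,5-dimethoxyphenyl)-4,4-dimethyl-3-[3,4-bis(tosyloxy)phenyl]cyclobutane-1-carboxylic acid F3. Oxalyl chloride converts it into (1R,2S,3S)-2-(3,5-dimethoxyphenyl)-4,4-dimethyl-3-[3,4-bis(tosyloxy)phenyl]cyclobutane-1-carbonyl chloride F4. Under the SnCl4 conditions of step 11 this epimerises at C7a by enolisation, and the route is rejoined at acid chloride 18, which closes to indanone 19.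

Step 5. Facial discrimination by the catalyst may be insufficient, or the acidic iridium hydride may move the double bond into conjugation before reduction, and either would lower the enantiomeric purity. The fallback sets out from ketone 6. Corey–Bakshi–Shibata reduction with (R)-2-methyl-CBS-oxazaborolidine and BH3·SMe2 (the carbonyl is flanked by a quaternary carbon and a CH2 group) gives (1S)-2,2-dimethyl-3-[3,4-bis(tosyloxy)phenyl]cyclopent-3-en-1-ol F5. Hydroxyl-directed hydrogenation with [Ir(cod)(PCy3)(py)]PF6 and H2 in CH2Cl2 delivers hydrogen to the alkene face syn to the hydroxyl group and gives (1S,3R)-2,2-dimethyl-3-[3,4-bis(tosyloxy)phenyl]cyclopentan-1-ol F6, with the aryl group trans to OH. Dess–Martin periodinane oxidation returns to ketone 7.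

Step 11. Enolisation of the acid chloride may be slower than its decomposition (decarbonylation or opening of the cyclobutane), so that any material with the acyl group trans to the dimethoxyphenyl ring fails to close. The fallback sets out from acid 17. Through acid chloride 18 and dimethylamine it gives (1S,2S,3S)-2-(3,5-dimethoxyphenyl)-N,N,4,4-tetramethyl-3-[3,4-bis(tosyloxy)phenyl]cyclobutane-1-carboxamide F7; material of the opposite configuration at C7a reacts alike. Tf2O and 2,4,6-collidine in CH2Cl2 (−78 → 40 °C) convert the amide into N-{[2-(3,5-dimethoxyphenyl)-4,4-dimethyl-3-[3,4-bis(tosyloxy)phenyl]cyclobutylidene]methylidene}-N-methylmethanaminium trifluoromethanesulfonate F8. This keteniminium salt is planar at C7a, so the earlier configuration there no longer matters. The dimethoxyphenyl ring attacks its electrophilic carbon (Vilsmeier–Haack-type acylation with an activated amide) and C7a is protonated from the convex face. This gives the cis-fused cyclic iminium salt N-[4,6-dimethoxy-1,1-dimethyl-2-[3,4-bis(tosyloxy)phenyl]-1,2,2a,7a-tetrahydro-7H-cyclobuta[a]inden-7-ylidene]-N-methylmethanaminium trifluoromethanesulfonate F9. Aqueous NaHCO3 hydrolyses it, and the route is rejoined at indanone 19.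

**Further compounds**

F1 | step 9 | (3R,4R,5R)-5-bromo-4-(3,5-dimethoxyphenyl)-2,2-dimethyl-3-[3,4-bis(tosyloxy)phenyl]cyclopentan-1-one (bromine trans to the 4-aryl group) | O=C1[C@H](Br)[C@@H](c2cc(OC)cc(OC)c2)[C@H](c2ccc(OS(=O)(=O)c3ccc(C)cc3)c(OS(=O)(=O)c3ccc(C)cc3)c2)C1(C)C
F2 | step 9 | methyl (1R,2S,3S)-2-(3,5-dimethoxyphenyl)-4,4-dimethyl-3-[3,4-bis(tosyloxy)phenyl]cyclobutane-1-carboxylate (ester trans to the dimethoxyphenyl group) | COC(=O)[C@@H]1[C@@H](c2cc(OC)cc(OC)c2)[C@H](c2ccc(OS(=O)(=O)c3ccc(C)cc3)c(OS(=O)(=O)c3ccc(C)cc3)c2)C1(C)C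
F3 | step 9 | (1R,2S,3S)-2-(3,5-dimethoxyphenyl)-4,4-dimethyl-3-[3,4-bis(tosyloxy)phenyl]cyclobutane-1-carboxylic acid | OC(=O)[C@@H]1[C@@H](c2cc(OC)cc(OC)c2)[C@H](c2ccc(OS(=O)(=O)c3ccc(C)cc3)c(OS(=O)(=O)c3ccc(C)cc3)c2)C1(C)C
F4 | step 9 | (1R,2S,3S)-2-(3,5-dimethoxyphenyl)-4,4-dimethyl-3-[3,4-bis(tosyloxy)phenyl]cyclobutane-1-carbonyl chloride | ClC(=O)[C@@H]1[C@@H](c2cc(OC)cc(OC)c2)[C@H](c2ccc(OS(=O)(=O)c3ccc(C)cc3)c(OS(=O)(=O)c3ccc(C)cc3)c2)C1(C)C
F5 | step 5 | (1S)-2,2-dimethyl-3-[3,4-bis(tosyloxy)phenyl]cyclopent-3-en-1-ol | O[C@H]1CC=C(c2ccc(OS(=O)(=O)c3ccc(C)cc3)c(OS(=O)(=O)c3ccc(C)cc3)c2)C1(C)C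
F6 | step 5 | (1S,3R)-2,2-dimethyl-3-[3,4-bis(tosyloxy)phenyl]cyclopentan-1-ol | O[C@H]1CC[C@H](c2ccc(OS(=O)(=O)c3ccc(C)cc3)c(OS(=O)(=O)c3ccc(C)cc3)c2)C1(C)C
F7 | step 11 | (1S,2S,3S)-2-(3,5-dimethoxyphenyl)-N,N,4,4-tetramethyl-3-[3,4-bis(tosyloxy)phenyl]cyclobutane-1-carboxamide | CN(C)C(=O)[C@H]1[C@@H](c2cc(OC)cc(OC)c2)[C@H](c2ccc(OS(=O)(=O)c3ccc(C)cc3)c(OS(=O)(=O)c3ccc(C)cc3)c2)C1(C)C
F8 | step 11 | N-{[2-(3,5-dimethoxyphenyl)-4,4-dimethyl-3-[3,4-bis(tosyloxy)phenyl]cyclobutylidene]methylidene}-N-methylmethanaminium trifluoromethanesulfonate (aryl centres as in 14) | C[N+](C)=C=C1[C@@H](c2cc(OC)cc(OC)c2)[C@H](c2ccc(OS(=O)(=O)c3ccc(C)cc3)c(OS(=O)(=O)c3ccc(C)cc3)c2)C1(C)C.[O-]S(=O)(=O)C(F)(F)F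
F9 | step 11 | N-[4,6-dimethoxy-1,1-dimethyl-2-[3,4-bis(tosyloxy)phenyl]-1,2,2a,7a-tetrahydro-7H-cyclobuta[a]inden-7-ylidene]-N-methylmethanaminium trifluoromethanesulfonate (ring centres as in 19) | COc1cc(OC)c2c(c1)[C@@H]1[C@H](C2=[N+](C)C)C(C)(C)[C@H]1c1ccc(OS(=O)(=O)c2ccc(C)cc2)c(OS(=O)(=O)c2ccc(C)cc2)c1.[O-]S(=O)(=O)C(F)(F)F
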